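**Plan**
- Retrosynthetic cuts, in order: C13=C14 and C13–C16 (ester olefination, methyl addition), C11=C12 (olefination of the C9 aldehyde), then both ring bonds C5–C10 and C8–C9 in one [4+2], then C1–C10, C6–C7, C5=C6 and C1=C2 of the open chain, back to pantolactone.
- Forward: pantolactone supplies C2–C5; C1 comes by methylenation, C6–C8/C17 by iodo-olefination and alkenyl coupling, C9–C11/C20 by B-alkyl coupling; rings A and B then form together; the C9 aldehyde is extended to C13, C3 and C8 are adjusted, and C14–C15 are added last.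
- Enabling feature: ring B (C5–C10) holds four contiguous stereocentres C5, C10, C9, C8 (trans fusion, C11 syn to C20, C17 syn to C11), the imprint of an endo addition of an (E)-enal C9=C10 to an (E,E)-diene C5=C6–C7=C8 across the C1–C4 tether that becomes ring A; C2–C3(O)–C4(CH3)2–C5 is the carbon skeleton of pantolactone.
- Stereochemistry: the C3 oxygen from (S)-pantolactone sits equatorial in the chair tether and relays the absolute sense to C5, C10, C9 and C8; C8–OH comes by retentive hydroxylation of the equatorial C8–H; the equatorial C3–Br is reset by axial hydrogen-atom delivery; C13=C14 (E) by Horner–Wadsworth–Emmons olefination.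

Key step: step 11

Remark: labdane numbering is used throughout (C20 = methyl on C10, C17 = methyl on C8) and syn/anti refer to the face of C20; the SMILES given is the (3R,5S,8S,9S,10R) antipode, for which (S)-pantolactone is the correct relay.

**Route**

Step 1
Reactants: 1 (S)-pantolactone
Product: 2 (3S)-3-(benzyloxy)-4,4-dimethyloxolan-2-one
Conditions: BnOC(=NH)CCl3 (1.3 equiv), TfOH (5 mol %), cyclohexane–CH2Cl2, 0 °C to rt
Reagents that add atoms: benzyl 2,2,2-trichloroacetimidate, ClC(Cl)(Cl)C(=N)OCc1ccccc1
Why: acid-catalysed O-benzylation through the trichloroacetimidate is base-free, so the α-stereocentre (future C3) should not epimerise.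

Step 2
Reactants: 2 (3S)-3-(benzyloxy)-4,4-dimethyloxolan-2-one
Product: 3 (3S)-3-(benzyloxy)-4,4-dimethyloxolan-2-ol (anomeric mixture)
Conditions: DIBAL-H (1.15 equiv), CH2Cl2, −78 °C; aq Rochelle salt
Reagents that add atoms: none
Why: DIBAL half-reduction of a lactone stops at the lactol because the tetrahedral aluminate is stable at −78 °C.

Step 3
Reactants: 3 (3S)-3-(benzyloxy)-4,4-dimethyloxolan-2-ol
Product: 5 (3R)-3-(benzyloxy)-2,2-dimethylpent-4-en-1-ol, via hydroxy aldehyde 4 (not isolated)
Conditions: Ph3PCH3Br (3 equiv), KOtBu (2.9 equiv), THF, 0 °C to rt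
Reagents that add atoms: methyltriphenylphosphonium bromide, C[P+](c1ccccc1)(c1ccccc1)c1ccccc1.[Br-]
Why: Wittig methylenation of the lactol through its ring-opened aldehyde adds C1 and frees the neopentyl C5 hydroxyl; the non-stabilised ylide should trap the α-alkoxy aldehyde faster than it enolises, and a benzyl ether cannot migrate to the alkoxide.

Step 4
Reactants: 5 (3R)-3-(benzyloxy)-2,2-dimethylpent-4-en-1-ol
Product: 6 (3R)-3-(benzyloxy)-2,2-dimethylpent-4-enal
Conditions: Dess–Martin periodinane (1.3 equiv), CH2Cl2, rt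
Reagents that add atoms: none
Why: Dess–Martin oxidation of the neopentyl alcohol gives an aldehyde without α-hydrogen, which can neither epimerise nor eliminate the β-benzyloxy group.

Step 5
Reactants: 6 (3R)-3-(benzyloxy)-2,2-dimethylpent-4-enal
Product: 7 (1E,4R)-4-(benzyloxy)-1-iodo-3,3-dimethylhexa-1,5-diene
Conditions: CrCl2 (6 equiv), CHI3 (2 equiv), THF–1,4-dioxane, 0 °C to rt
Reagents that add atoms: iodoform, IC(I)I
Why: Takai iodo-olefination should give the (E)-alkenyl iodide (C5=C6), the anti elimination from the gem-dichromium adduct being reinforced by the α-quaternary centre.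

Step 6
Reactants: 7 (1E,4R)-4-(benzyloxy)-1-iodo-3,3-dimethylhexa-1,5-diene; 8 (E)-prop-1-enylboronic acid
Product: 9 (3R,5E,7E)-3-(benzyloxy)-4,4-dimethylnona-1,5,7-triene
Conditions: Pd(PPh3)4 (5 mol %), aq KOH (3 equiv), THF, 50 °C
Reagents that add atoms: none
Why: Suzuki–Miyaura coupling proceeds with retention at both alkenyl partners, so the (E,E)-diene C5=C6–C7=C8 is obtained with defined geometry while the monosubstituted alkene is untouched.

Step 7
Reactants: 10 ethyl acetoacetate
Product: 11 ethyl (E)-3-{[(trifluoromethyl)sulfonyl]oxy}but-2-enoate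
Conditions: Tf2O (1.2 equiv), 25 % aq Me4NOH (3 equiv), toluene, 5 °C to rt
Reagents that add atoms: trifluoromethanesulfonic anhydride, O=S(=O)(OS(=O)(=O)C(F)(F)F)C(F)(F)F
Why: biphasic O-triflation of the non-chelated tetraalkylammonium enolate of a β-keto ester should give the (E)-enol triflate, with OTf trans to the ester.

Step 8
Reactants: 9 (3R,5E,7E)-3-(benzyloxy)-4,4-dimethylnona-1,5,7-triene; 11 ethyl (E)-3-{[(trifluoromethyl)sulfonyl]oxy}but-2-enoate
Product: 13 ethyl (2E,6R,8E,10E)-6-(benzyloxy)-3,7,7-trimethyldodeca-2,8,10-trienoate, via alkylborane 12 (not isolated)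
Conditions: 9-BBN dimer (0.65 equiv), THF, 0 °C to rt; then 11 (1.2 equiv), PdCl2(dppf) (5 mol %), AsPh3 (10 mol %), Cs2CO3 (2.5 equiv), DMF–H2O, rt
Reagents that add atoms: none
Why: 9-BBN hydroborates the monosubstituted alkene far faster than the 1,4-disubstituted diene and places boron on C1, and the B-alkyl Suzuki–Miyaura coupling retains the triflate geometry, so the C1–C10 bond forms with C9=C10 fixed as E (ester trans to the tether).

Step 9
Reactants: 13 ethyl (2E,6R,8E,10E)-6-(benzyloxy)-3,7,7-trimethyldodeca-2,8,10-trienoate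
Product: 14 (2E,6R,8E,10E)-6-(benzyloxy)-3,7,7-trimethyldodeca-2,8,10-trien-1-ol
Conditions: DIBAL-H (2.5 equiv), CH2Cl2, −78 °C
Reagents that add atoms: none
Why: DIBAL 1,2-reduction of an enoate gives the allylic alcohol without touching the diene or the benzyl ether.

Step 10
Reactants: 14 (2E,6R,8E,10E)-6-(benzyloxy)-3,7,7-trimethyldodeca-2,8,10-trien-1-ol
Product: 15 (2E,6R,8E,10E)-6-(benzyloxy)-3,7,7-trimethyldodeca-2,8,10-trienal
Conditions: MnO2 (15 equiv), CH2Cl2, rt
Reagents that add atoms: none
Why: MnO2 allylic oxidation is neutral and selective for the allylic alcohol, so the (E)-enal should form without E/Z scrambling.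

Step 11
Reactants: 15 (2E,6R,8E,10E)-6-(benzyloxy)-3,7,7-trimethyldodeca-2,8,10-trienal
Product: 16 (1R,2R,4aS,6R,8aR)-6-(benzyloxy)-2,5,5,8a-tetramethyl-1,2,4a,5,6,7,8,8a-octahydronaphthalene-1-carbaldehyde
Conditions: Me2AlCl (0.5 equiv, promoter, not consumed), CH2Cl2, −78 to −20 °C; chromatography
Reagents that add atoms: none
Why: The aluminium Lewis acid binds the formyl oxygen and lowers the LUMO of the C9=C10 enal, so the tethered (E,E)-diene adds in a concerted but asynchronous [4+2] in which the C5–C10 bond to the β-carbon runs ahead of C8–C9. The closest known reaction type is the Lewis-acid-promoted type-1 intramolecular Diels–Alder reaction of (E,E,E)-deca-2,8,10-trienals to trans-fused octalins, here with a β,β-disubstituted enal. Ring B is the new cyclohexene from suprafacial union of C5–C8 with C9=C10, and ring A closes as a six-membered carbocycle through the C5–C10 bond across the four-carbon tether C1–C4 folded as a chair. C9 and C10 follow from the (E)-enal geometry (formyl syn to C20), C8 from the (E)-C7=C8 geometry together with the endo formyl group (C17 syn to the formyl group), the trans C5/C10 fusion from the endo-formyl, anti-tether chair, and the absolute sense of all four from the C3 benzyloxy group sitting equatorial in that chair. The step needs endo over exo addition and one diene face: Lewis-acid complexation sharpens the endo preference, the stereodefined alkenes from steps 5–8 remove geometric ambiguity, and the C4 gem-dimethyl group raises the population of the folded conformer. The two facial isomers are diastereomers, so the minor one should be removable by chromatography before the C3 stereocentre is erased.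

Step 12
Reactants: 16 octalin aldehyde; 17 diethyl [2-(methoxy(methyl)amino)-2-oxoethyl]phosphonate
Product: 18 (2E)-3-[(6-benzyloxy-2,5,5,8a-tetramethyl-1,2,4a,5,6,7,8,8a-octahydronaphthalen-1-yl)]-N-methoxy-N-methylprop-2-enamide (ring configuration as in 16)
Conditions: NaH (1.4 equiv), THF, 0 °C to rt
Reagents that add atoms: none
Why: Horner–Wadsworth–Emmons olefination of the aldehyde adds C12 and C13 as an (E)-enamide, and C9 keeps its more stable equatorial configuration.

Step 13
Reactants: 18 unsaturated N-methoxy-N-methylamide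
Product: 20 3-[(1R,2R,4aS,6R,8aS)-6-hydroxy-2,5,5,8a-tetramethyldecahydronaphthalen-1-yl]-N-methoxy-N-methylpropanamide, via saturated benzyl ether 19 (not isolated)
Conditions: H2 (3 atm), 20 % Pd(OH)2/C, EtOAc–EtOH, rt
Reagents that add atoms: none
Why: catalytic hydrogenation saturates C6=C7 and C11=C12 and then hydrogenolyses the benzyl ether; no stereocentre is created, and hydrogen pressure should let saturation outrun double-bond migration towards C8.

Step 14
Reactants: 20 hydroxy amide
Product: 22 3-[(1S,2S,4aS,8aR)-2-hydroxy-2,5,5,8a-tetramethyl-6-oxodecahydronaphthalen-1-yl]-N-methoxy-N-methylpropanamide, via keto amide 21 (not isolated)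
Conditions: TFDO (ca. 3.5 equiv, solution in CF3COCH3), CH2Cl2, −20 to 0 °C
Reagents that add atoms: methyl(trifluoromethyl)dioxirane, CC1(OO1)C(F)(F)F
Why: dioxirane oxidation first converts the C3 carbinol to the ketone and then inserts oxygen with retention into the equatorial tertiary C8–H, which is activated by relief of the C17/C20 1,3-diaxial strain, while the ketone and the amide deactivate ring A and the chain and the axial C5–H and C9–H are shielded.

Step 15
Reactants: 22 keto hydroxy amide
Product: 24 3-[(1S,2S,4aS,8aR)-6-bromo-2-hydroxy-2,5,5,8a-tetramethyl-1,2,3,4,4a,5,8,8a-octahydronaphthalen-1-yl]-N-methoxy-N-methylpropanamide, via silyl hydrazone 23 (not isolated)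
Conditions: TBSNHNHTBS (1.3 equiv), Sc(OTf)3 (1 mol %), CHCl3, 60 °C; evaporate; then Br2 (2.2 equiv), BTMG (6 equiv), CH2Cl2, 0 °C to rt
Reagents that add atoms: bromine, BrBr
Why: Barton-type vinyl halide synthesis from the N-silyl hydrazone; only C2 carries hydrogen next to C3, so the bromoalkene can only form as C2=C3–Br.

Step 16
Reactants: 24 alkenyl bromide
Product: 25 3-[(1S,2S,4aS,6R,8aR)-6-bromo-2-hydroxy-2,5,5,8a-tetramethyldecahydronaphthalen-1-yl]-N-methoxy-N-methylpropanamide
Conditions: Mn(dpm)3 (10 mol %), PhSiH3 (2 equiv), t-BuOOH (2 equiv), i-PrOH, rt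
Reagents that add atoms: none
Why: metal-hydride hydrogen-atom-transfer hydrogenation adds H to C2 to give the α-bromo C3 radical without C–Br hydrogenolysis, and the second hydrogen should arrive axially on the face anti to C20 and the axial C4 methyl, giving the thermodynamically favoured equatorial bromide (3R, syn to C20).

Step 17
Reactants: 25 bromo hydroxy amide
Product: 26 4-[(1S,2S,4aS,6R,8aR)-6-bromo-2-hydroxy-2,5,5,8a-tetramethyldecahydronaphthalen-1-yl]butan-2-one
Conditions: MeMgBr (3.5 equiv), THF, 0 °C; aq NH4Cl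
Reagents that add atoms: methylmagnesium bromide, C[Mg]Br
Why: Weinreb ketone synthesis: the chelated tetrahedral adduct prevents over-addition, one equivalent is spent on the C8 hydroxyl, and the equatorial neopentyl bromide is inert to the Grignard reagent at 0 °C.

Step 18
Reactants: 26 methyl ketone; 27 triethyl phosphonoacetate
Product: 28 ethyl (2E)-5-[(1S,2S,4aS,6R,8aR)-6-bromo-2-hydroxy-2,5,5,8a-tetramethyldecahydronaphthalen-1-yl]-3-methylpent-2-enoate
Conditions: NaH (5 equiv), 27 (4 equiv), THF, 0 to 50 °C; chromatographic removal of the (Z)-isomer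
Reagents that add atoms: none
Why: Horner–Wadsworth–Emmons olefination of the methyl ketone places the ester trans to the larger C12 chain (E favoured, minor Z-isomer separable), and the equatorial bromide has no antiperiplanar hydrogen for E2 elimination.

Step 19
Reactants: 28 (E)-enoate
Product: 29 (3R,5S,8S,9S,10R)-3-bromolabd-13(E)-ene-8,15-diol (target)
Conditions: DIBAL-H (4 equiv), CH2Cl2, −78 °C; aq Rochelle salt
Reagents that add atoms: none
Why: DIBAL 1,2-reduction of the enoate gives the allylic alcohol with the alkene geometry intact, and the secondary bromide and tertiary alkoxide are unaffected at −78 °C.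

**Compound list**

1 | (S)-pantolactone | CC1(C)COC(=O)[C@H]1O | starting material
2 | (3S)-3-(benzyloxy)-4,4-dimethyloxolan-2-one | CC1(C)COC(=O)[C@H]1OCc1ccccc1 | intermediate
3 | (3S)-3-(benzyloxy)-4,4-dimethyloxolan-2-ol | CC1(C)COC(O)[C@H]1OCc1ccccc1 | intermediate
4 | (2S)-2-(benzyloxy)-4-hydroxy-3,3-dimethylbutanal (open-chain form, not isolated) | O=C[C@@H](OCc1ccccc1)C(C)(C)CO | intermediate
5 | (3R)-3-(benzyloxy)-2,2-dimethylpent-4-en-1-ol | C=C[C@@H](OCc1ccccc1)C(C)(C)CO | intermediate
6 | (3R)-3-(benzyloxy)-2,2-dimethylpent-4-enal | C=C[C@@H](OCc1ccccc1)C(C)(C)C=O | intermediate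
7 | (1E,4R)-4-(benzyloxy)-1-iodo-3,3-dimethylhexa-1,5-diene | C=C[C@@H](OCc1ccccc1)C(C)(C)/C=C/I | intermediate
8 | (E)-prop-1-enylboronic acid | C/C=C/B(O)O | starting material
9 | (3R,5E,7E)-3-(benzyloxy)-4,4-dimethylnona-1,5,7-triene | C=C[C@@H](OCc1ccccc1)C(C)(C)/C=C/C=C/C | intermediate
10 | ethyl acetoacetate | CCOC(=O)CC(C)=O | starting material
11 | ethyl (E)-3-{[(trifluoromethyl)sulfonyl]oxy}but-2-enoate | CCOC(=O)/C=C(C)/OS(=O)(=O)C(F)(F)F | intermediate
12 | 9-[(3R,5E,7E)-3-(benzyloxy)-4,4-dimethylnona-5,7-dien-1-yl]-9-borabicyclo[3.3.1]nonane (not isolated) | C1CCC2CCCC1B2CC[C@@H](OCc1ccccc1)C(C)(C)/C=C/C=C/C | intermediate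
13 | ethyl (2E,6R,8E,10E)-6-(benzyloxy)-3,7,7-trimethyldodeca-2,8,10-trienoate | CCOC(=O)/C=C(\C)CC[C@@H](OCc1ccccc1)C(C)(C)/C=C/C=C/C | intermediate
14 | (2E,6R,8E,10E)-6-(benzyloxy)-3,7,7-trimethyldodeca-2,8,10-trien-1-ol | OC/C=C(\C)CC[C@@H](OCc1ccccc1)C(C)(C)/C=C/C=C/C | intermediate
15 | (2E,6R,8E,10E)-6-(benzyloxy)-3,7,7-trimethyldodeca-2,8,10-trienal (cycloaddition precursor) | O=C/C=C(\C)CC[C@@H](OCc1ccccc1)C(C)(C)/C=C/C=C/C | intermediate
16 | (1R,2R,4aS,6R,8aR)-6-(benzyloxy)-2,5,5,8a-tetramethyl-1,2,4a,5,6,7,8,8a-octahydronaphthalene-1-carbaldehyde (trans-fused Δ6-octalin; C20, C9–CHO, C17 and C3–OBn on one face, H5 on the other) | O=C[C@H]1[C@]2(C)CC[C@@H](OCc3ccccc3)C(C)(C)[C@H]2C=C[C@H]1C | intermediate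
17 | diethyl [2-(methoxy(methyl)amino)-2-oxoethyl]phosphonate | CCOP(=O)(CC(=O)N(C)OC)OCC | starting material
18 | (E)-N-methoxy-N-methyl acrylamide on C9 of octalin 16 (ring configuration as in 16) | CON(C)C(=O)/C=C/[C@H]1[C@]2(C)CC[C@@H](OCc3ccccc3)C(C)(C)[C@H]2C=C[C@H]1C | intermediate
19 | saturated 3-benzyloxy decalin N-methoxy-N-methylpropanamide (not isolated; ring configuration as in 16) | CON(C)C(=O)CC[C@H]1[C@]2(C)CC[C@@H](OCc3ccccc3)C(C)(C)[C@H]2CC[C@H]1C | intermediate
20 | 3-[(1R,2R,4aS,6R,8aS)-6-hydroxy-2,5,5,8a-tetramethyldecahydronaphthalen-1-yl]-N-methoxy-N-methylpropanamide (C3–OH equatorial, syn to C20) | CON(C)C(=O)CC[C@H]1[C@]2(C)CC[C@@H](O)C(C)(C)[C@H]2CC[C@H]1C | intermediate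
21 | 3-oxo analogue of 20 with C8–H (not isolated) | CON(C)C(=O)CC[C@H]1[C@]2(C)CCC(=O)C(C)(C)[C@H]2CC[C@H]1C | intermediate
22 | 3-[(1S,2S,4aS,8aR)-2-hydroxy-2,5,5,8a-tetramethyl-6-oxodecahydronaphthalen-1-yl]-N-methoxy-N-methylpropanamide (C8–OH equatorial, anti to C20) | CON(C)C(=O)CC[C@H]1[C@]2(C)CCC(=O)C(C)(C)[C@H]2CC[C@]1(C)O | intermediate
23 | N-tert-butyldimethylsilyl hydrazone of 22 at C3 (not isolated) | CON(C)C(=O)CC[C@H]1[C@]2(C)CCC(=NN[Si](C)(C)C(C)(C)C)C(C)(C)[C@H]2CC[C@]1(C)O | intermediate
24 | 3-bromo-Δ2 alkenyl bromide, 8-hydroxy N-methoxy-N-methylamide | CON(C)C(=O)CC[C@H]1[C@]2(C)CC=C(Br)C(C)(C)[C@H]2CC[C@]1(C)O | intermediate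
25 | 3-[(1S,2S,4aS,6R,8aR)-6-bromo-2-hydroxy-2,5,5,8a-tetramethyldecahydronaphthalen-1-yl]-N-methoxy-N-methylpropanamide (C3–Br equatorial, syn to C20) | CON(C)C(=O)CC[C@H]1[C@]2(C)CC[C@@H](Br)C(C)(C)[C@H]2CC[C@]1(C)O | intermediate
26 | 4-[(1S,2S,4aS,6R,8aR)-6-bromo-2-hydroxy-2,5,5,8a-tetramethyldecahydronaphthalen-1-yl]butan-2-one | CC(=O)CC[C@H]1[C@]2(C)CC[C@@H](Br)C(C)(C)[C@H]2CC[C@]1(C)O | intermediate
27 | triethyl phosphonoacetate | CCOC(=O)CP(=O)(OCC)OCC | starting material
28 | ethyl (2E)-5-[(1S,2S,4aS,6R,8aR)-6-bromo-2-hydroxy-2,5,5,8a-tetramethyldecahydronaphthalen-1-yl]-3-methylpent-2-enoate | CCOC(=O)/C=C(\C)CC[C@H]1[C@]2(C)CC[C@@H](Br)C(C)(C)[C@H]2CC[C@]1(C)O | intermediate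
29 | (2E)-5-[(1S,2S,4aS,6R,8aR)-6-bromo-2-hydroxy-2,5,5,8a-tetramethyldecahydronaphthalen-1-yl]-3-methylpent-2-en-1-ol, i.e. (3R,5S,8S,9S,10R)-3-bromolabd-13(E)-ene-8,15-diol | C/C(=C\CO)CC[C@H]1[C@]2(C)CC[C@@H](Br)C(C)(C)[C@H]2CC[C@]1(C)O | target

**Step count**
Total: 19 steps. Longest linear sequence: 18 steps (steps 1–6 and 8–19 from (S)-pantolactone); step 7 is a one-step side branch.

**Steps most likely to fail**

Step 11. The cycloaddition may stall because the β,β-disubstituted enal is a weak dienophile, the Lewis acid may instead cause E/Z scrambling or oligomerisation, and endo or facial selectivity may erode. The fallback is an ionic Diels–Alder reaction that sets out from 15 and returns at 16. Aldehyde 15 is acetalised with 1,2-bis(trimethylsilyloxy)ethane and catalytic TMSOTf at −78 °C to give trienyl dioxolane F1. Catalytic TfOH in CH2Cl2 at −78 °C opens the acetal to an alkoxyallyl cation, a much stronger dienophile that closes the same C5–C10 and C8–C9 bonds to give cycloadduct dioxolane F2. PPTS in wet acetone then releases aldehyde 16.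

Step 14. The dioxirane may attack competing C–H bonds (ring methylenes, the N-methoxy-N-methyl group) or stop after the alcohol oxidation. The fallback sets out from 20 and returns at 22 and decouples the two oxidations. Dess–Martin oxidation gives keto amide 21 as an isolated compound. The C8–H bond is then hydroxylated under catalyst control with a non-haem iron PDP complex, H2O2 and AcOH in MeCN; this iron-oxo rebound process is stereoretentive and its ligand discriminates sterically for the exposed equatorial tertiary C–H. No compound outside the list arises (F0).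

Step 16. Hydrogen-atom transfer to the hindered bromoalkene may be slow, bromine may be lost by over-reduction, or the second hydrogen may arrive from the wrong face; the preceding hydrazone bromination may also divert to rearranged products. The fallback sets out from 22 and returns at 25, bypassing 24. K-Selectride in THF at −78 °C delivers hydride equatorially to the C3 ketone, much faster than to the amide, to give axial alcohol F3. Appel bromination (CBr4, PPh3, CH2Cl2) then displaces the axial oxyphosphonium group with inversion to give equatorial bromide 25; the tertiary C8 alcohol is too hindered to be activated.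

Further compounds
F1 | step 11 | 2-[(1E,5R,7E,9E)-5-(benzyloxy)-2,6,6-trimethylundeca-1,7,9-trien-1-yl]-1,3-dioxolane | C1COC(O1)/C=C(\C)CC[C@@H](OCc1ccccc1)C(C)(C)/C=C/C=C/C
F2 | step 11 | 1,3-dioxolane acetal of aldehyde 16 (ring configuration as in 16) | C1COC(O1)[C@H]1[C@]2(C)CC[C@@H](OCc3ccccc3)C(C)(C)[C@H]2C=C[C@H]1C
F0 | step 14 | none | none
F3 | step 16 | C3 axial alcohol (hydroxyl anti to C20), 8-hydroxy N-methoxy-N-methylamide | CON(C)C(=O)CC[C@H]1[C@]2(C)CC[C@H](O)C(C)(C)[C@H]2CC[C@]1(C)O
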